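**Retrosynthetic overview**
1. The ring C8–C9–C10–C11–C12 is a β-hydroxy ketone (C9=O, C8–H, C12–OH) whose carbons C9 and C12 sit cis on C10=C11. Cutting C8–C12 (retro-aldol) gives a (Z)-2-chloro-ene-1,4-dione, and tying its C9 enol oxygen to the acyl carbon C12 gives enol lactone 14, a (Z)-4-chloro-5-ylidenefuran-2(5H)-one (ring O–C12–C11–C10–C9, exocyclic C9=C8).
2. Key step: (Z)-oct-2-enylbarium adds to the lactone carbonyl (C12–C13), the ring oxygen leaves as the C8=C9 enolate, and this enolate closes C8–C12. One operation joins the side chain and makes quaternary C12, C8, the chloro-enone and the carbocycle.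
3. 14 comes from aldehyde 9 (C1–C8) and 4-chlorofuran-2(5H)-one by vinylogous aldol–elimination. 9 comes from D-threitol acetonide (C6, C7), Brown allylation (C5) and cross-metathesis with methyl acrylate (C1–C3).
4. Ring order: dioxolane (bought, temporary) → furanone (from tetronic acid, temporary) → cyclopentenone (step 11, made from the furanone); then acetonide/silyl removal and triacetylation.

Key step: step 11

Remark: prostanoid numbering of the target (C1 = ester carbon, C8 and C12 = ring carbons carrying the chains) is used for all intermediates. Organobarium species are drawn with covalent Ba–C/Ba–O bonds in SMILES for bookkeeping only. 4-Chlorofuran-2(5H)-one is made (step 8) and not assumed purchasable.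

**Step 1**
Reactants: 1 (4R,5R)-2,2-dimethyl-1,3-dioxolane-4,5-dimethanol (2,3-O-isopropylidene-D-threitol)
Product: 2 [(4R,5R)-5-(benzyloxymethyl)-2,2-dimethyl-1,3-dioxolan-4-yl]methanol
Conditions: NaH (1.0 equiv), BnBr (1.0 equiv), THF/DMF, 0 °C → rt
Reagents that add atoms: benzyl bromide, BrCc1ccccc1
Why: Williamson etherification of the monoalkoxide; the two hydroxyls of the C2-symmetric diol are equivalent, so monoprotection needs only stoichiometry and no stereocentre is touched.

**Step 2**
Reactants: 2 [(4R,5R)-5-(benzyloxymethyl)-2,2-dimethyl-1,3-dioxolan-4-yl]methanol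
Product: 3 4-O-benzyl-2,3-O-isopropylidene-D-threose [(4S,5R)-5-(benzyloxymethyl)-2,2-dimethyl-1,3-dioxolane-4-carbaldehyde]
Conditions: (COCl)2, DMSO, CH2Cl2, −78 °C; Et3N, −78 → 0 °C
Reagents that add atoms: none
Why: Swern oxidation gives the aldehyde at low temperature and should not epimerise the adjacent dioxolane stereocentre (C6).

**Step 3**
Reactants: 3 4-O-benzyl-2,3-O-isopropylidene-D-threose
Product: 4 (4S,5R,6R)-7-(benzyloxy)-5,6-(isopropylidenedioxy)hept-1-en-4-ol
Conditions: (−)-Ipc2BOMe [series from (+)-α-pinene], allylMgBr, Et2O, 0 °C → rt; then 3, −78 °C; then NaOH, H2O2, rt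
Reagents that add atoms: (−)-B-allyldiisopinocampheylborane (made in the flask from allylmagnesium bromide and (−)-B-methoxydiisopinocampheylborane), C=CCB([C@@H]1C[C@@H]2C[C@H]([C@H]1C)C2(C)C)[C@@H]1C[C@@H]2C[C@H]([C@H]1C)C2(C)C
Why: Brown allylboration; the reagent from (+)-α-pinene delivers allyl to the Si face of the aldehyde through a chair six-membered transition state, setting C5 as S (5,6-syn) under reagent control that should override the weaker Felkin preference of the substrate.

**Step 4**
Reactants: 4 (4S,5R,6R)-7-(benzyloxy)-5,6-(isopropylidenedioxy)hept-1-en-4-ol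
Product: 5 (4S,5S,6R)-7-(benzyloxy)-4-(tert-butyldimethylsilyloxy)-5,6-(isopropylidenedioxy)hept-1-ene
Conditions: TBSOTf, 2,6-lutidine, CH2Cl2, −78 → 0 °C
Reagents that add atoms: tert-butyldimethylsilyl triflate, CC(C)(C)[Si](C)(C)OS(=O)(=O)C(F)(F)F
Why: silylation of the hindered secondary alcohol gives an ether that should survive metathesis, hydrogenation, the aldol–elimination and the organobarium step and later leaves together with the acetonide.

**Step 5**
Reactants: 5 (4S,5S,6R)-7-(benzyloxy)-4-(tert-butyldimethylsilyloxy)-5,6-(isopropylidenedioxy)hept-1-ene; 6 methyl acrylate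
Product: 7 methyl (2E,5S,6S,7R)-8-(benzyloxy)-5-(tert-butyldimethylsilyloxy)-6,7-(isopropylidenedioxy)oct-2-enoate
Conditions: second-generation Grubbs catalyst [RuCl2(=CHPh)(PCy3)(H2IMes)] (5 mol%), methyl acrylate (5 equiv), CH2Cl2, 40 °C
Reagents that add atoms: none
Why: olefin cross-metathesis of a terminal alkene and an acrylate is a selective pairing (the electron-poor partner does not homodimerise) and should give the (E)-enoate, installing C1–C3 in one step.

**Step 6**
Reactants: 7 methyl (2E,5S,6S,7R)-8-(benzyloxy)-5-(tert-butyldimethylsilyloxy)-6,7-(isopropylidenedioxy)oct-2-enoate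
Product: 8 methyl (5S,6S,7R)-5-(tert-butyldimethylsilyloxy)-8-hydroxy-6,7-(isopropylidenedioxy)octanoate
Conditions: H2 (1 atm), Pd(OH)2 on carbon, EtOAc, rt
Reagents that add atoms: none
Why: catalytic hydrogenation saturates the enoate and hydrogenolyses the benzyl ether in the same operation, while silyl ether, acetonide and ester are inert.

**Step 7**
Reactants: 8 methyl (5S,6S,7R)-5-(tert-butyldimethylsilyloxy)-8-hydroxy-6,7-(isopropylidenedioxy)octanoate
Product: 9 methyl (5S,6S,7S)-5-(tert-butyldimethylsilyloxy)-6,7-(isopropylidenedioxy)-8-oxooctanoate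
Conditions: Dess–Martin periodinane, pyridine (buffer), CH2Cl2, 0 °C → rt; used crude
Reagents that add atoms: none
Why: Dess–Martin oxidation gives the α-alkoxy aldehyde under near-neutral conditions that should not epimerise C7.

**Step 8**
Reactants: 10 tetronic acid (4-hydroxyfuran-2(5H)-one)
Product: 11 4-chlorofuran-2(5H)-one
Conditions: (COCl)2, DMF (cat.), CH2Cl2, 0 °C → rt
Reagents that add atoms: oxalyl chloride, O=C(Cl)C(=O)Cl
Why: Vilsmeier-type activation converts the vinylogous acid into the vinylogous acid chloride, the reaction type used for 4-halofuranones.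

**Step 9**
Reactants: 9 methyl (5S,6S,7S)-5-(tert-butyldimethylsilyloxy)-6,7-(isopropylidenedioxy)-8-oxooctanoate; 11 4-chlorofuran-2(5H)-one
Product: 14 methyl (5S,6S,7R,8Z)-5-(tert-butyldimethylsilyloxy)-8-(3-chloro-5-oxofuran-2(5H)-ylidene)-6,7-(isopropylidenedioxy)octanoate, via silyloxyfuran 12 (not isolated), via aldol silyl ether 13 (not isolated)
Conditions: 11, TBSOTf, i-Pr2NEt, CH2Cl2, 0 °C; then 9, −78 °C → rt; then DBU, rt
Reagents that add atoms: none
Why: vinylogous Mukaiyama aldol addition of the in situ silyloxyfuran to the aldehyde, then E1cB loss of silanolate through the furanolate, should give the γ-ylidenebutenolide as the (Z)-isomer (C7 branch next to the ring oxygen, away from the chlorine on C10); both aldol stereocentres are erased and C7 is not involved.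

**Step 10**
Reactants: 15 (Z)-oct-2-en-1-ol
Product: 16 (Z)-1-chlorooct-2-ene
Conditions: NCS, Me2S, CH2Cl2, −20 → 0 °C
Reagents that add atoms: N-chlorosuccinimide, O=C1CCC(=O)N1Cl
Why: Corey–Kim chlorination replaces the allylic hydroxyl by SN2 attack of chloride on the alkoxysulfonium ion, which should keep the (Z)-geometry and avoid allylic transposition.

**Step 11**
Reactants: 14 methyl (5S,6S,7R,8Z)-5-(tert-butyldimethylsilyloxy)-8-(3-chloro-5-oxofuran-2(5H)-ylidene)-6,7-(isopropylidenedioxy)octanoate; 16 (Z)-1-chlorooct-2-ene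
Product: 20 methyl (5S,6S,7R,8R,12S,14Z)-5-(tert-butyldimethylsilyloxy)-10-chloro-12-hydroxy-6,7-(isopropylidenedioxy)-9-oxoprosta-10,14-dien-1-oate, via (Z)-oct-2-enylbarium chloride 17 (not isolated), via barium lactol alkoxide 18 (not isolated), via barium keto-enolate 19 (not isolated)
Conditions: activated zerovalent barium from BaI2 + lithium biphenylide (LiC12H10, 2 equiv), THF, rt; 16 (1.1 equiv), −78 °C; then 14, −78 → −30 °C; sat. aq. NH4Cl
Reagents that add atoms: none
Why: Proposed new method: the allylbarium 17 (a reagent class known to add to ketones and aldehydes at its α-carbon with retention of Z geometry at −78 °C) should add 1,2 to the enol-lactone carbonyl C12 of 14, and collapse of lactol alkoxide 18 expels the ring oxygen as the C9 enolate, so that ketone C12 and the regiodefined (Z)-enolate C8=C9 of 19 are generated together across the cis C10=C11 bond and close the C8–C12 bond by intramolecular aldol addition. The closest known reaction types are the Fujimoto–Belleau reaction (Grignard reagent plus enol lactone, ring opening, aldol closure) and the base-mediated cyclisation of (Z)-ene-1,4-diones to 4-hydroxycyclopent-2-enones; their combination with an allylbarium on a γ-ylidenebutenolide is what is new. The cyclopentenone closes in the 5-(enolendo)-exo-trig mode, formally strained but the normal course for cis-enediones because the cis alkene holds C8 and C12 within bonding distance (it can also be viewed as a conrotatory 4π closure of the oxido-pentadienyl unit C8–C12). C8 is controlled by C7: the (Z)-enolate geometry inherited from the (Z)-ylidene lactone lets barium bridge O9 and the dioxolane oxygen on C7 in a six-membered chelate, the C6 branch shields one enolate face and C12 bonds to the other (the chelate also keeps the C7–O bond in the enolate plane and so retards β-elimination). C12 is controlled by the closure geometry: the ketone reacts through its s-cis conformer (oxygen turned inward, the s-trans form suffers allylic 1,3-strain with C9), which puts the new alkoxide on the face of the C7 branch where the same barium can hold it and the octenyl chain trans to C7, also the thermodynamically preferred arrangement should the aldol equilibrate. The step needs attack at the lactone carbonyl in preference to the methyl ester, to C10 (addition–elimination of chloride) and to deprotonation at C7, which the enol-ester activation of C12, the hard allylmetal, near-stoichiometric reagent and −78 °C are expected to secure.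

**Step 12**
Reactants: 20 methyl (5S,6S,7R,8R,12S,14Z)-5-(tert-butyldimethylsilyloxy)-10-chloro-12-hydroxy-6,7-(isopropylidenedioxy)-9-oxoprosta-10,14-dien-1-oate
Product: 21 methyl (5S,6R,7R,8R,12S,14Z)-10-chloro-5,6,7,12-tetrahydroxy-9-oxoprosta-10,14-dien-1-oate
Conditions: anhydrous HCl (0.1 M) in MeOH, 0 °C → rt; NaHCO3 quench
Reagents that add atoms: none
Why: acid-catalysed transacetalisation and methanolysis of the silyl ether in methanol should release the triol while the solvent keeps the methyl ester (no δ-lactone from C5–OH) and the tertiary γ-hydroxy enone does not ionise.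

**Step 13**
Reactants: 21 methyl (5S,6R,7R,8R,12S,14Z)-10-chloro-5,6,7,12-tetrahydroxy-9-oxoprosta-10,14-dien-1-oate
Product: 22 Punaglandin 2
Conditions: Ac2O, pyridine, 0 °C → rt (no acyl-transfer catalyst)
Reagents that add atoms: acetic anhydride, CC(=O)OC(C)=O
Why: acetylation in pyridine esterifies the three secondary hydroxyls and should leave the hindered tertiary C12–OH free, giving the target.

**Compound list**
1 | (4R,5R)-2,2-dimethyl-1,3-dioxolane-4,5-dimethanol (2,3-O-isopropylidene-D-threitol) | OC[C@H]1OC(C)(C)O[C@@H]1CO | starting material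
2 | [(4R,5R)-5-(benzyloxymethyl)-2,2-dimethyl-1,3-dioxolan-4-yl]methanol | c1ccccc1COC[C@H]2OC(C)(C)O[C@@H]2CO | intermediate
3 | 4-O-benzyl-2,3-O-isopropylidene-D-threose, (4S,5R)-5-(benzyloxymethyl)-2,2-dimethyl-1,3-dioxolane-4-carbaldehyde | c1ccccc1COC[C@H]2OC(C)(C)O[C@@H]2C=O | intermediate
4 | (4S,5R,6R)-7-(benzyloxy)-5,6-(isopropylidenedioxy)hept-1-en-4-ol | c1ccccc1COC[C@H]2OC(C)(C)O[C@@H]2[C@H](CC=C)O | intermediate
5 | (4S,5S,6R)-7-(benzyloxy)-4-(tert-butyldimethylsilyloxy)-5,6-(isopropylidenedioxy)hept-1-ene | c1ccccc1COC[C@H]2OC(C)(C)O[C@@H]2[C@H](CC=C)O[Si](C)(C)C(C)(C)C | intermediate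
6 | methyl acrylate | C=CC(=O)OC | starting material
7 | methyl (2E,5S,6S,7R)-8-(benzyloxy)-5-(tert-butyldimethylsilyloxy)-6,7-(isopropylidenedioxy)oct-2-enoate | c1ccccc1COC[C@H]2OC(C)(C)O[C@@H]2[C@H](C/C=C/C(=O)OC)O[Si](C)(C)C(C)(C)C | intermediate
8 | methyl (5S,6S,7R)-5-(tert-butyldimethylsilyloxy)-8-hydroxy-6,7-(isopropylidenedioxy)octanoate | OC[C@H]1OC(C)(C)O[C@@H]1[C@H](CCCC(=O)OC)O[Si](C)(C)C(C)(C)C | intermediate
9 | methyl (5S,6S,7S)-5-(tert-butyldimethylsilyloxy)-6,7-(isopropylidenedioxy)-8-oxooctanoate | O=C[C@H]1OC(C)(C)O[C@@H]1[C@H](CCCC(=O)OC)O[Si](C)(C)C(C)(C)C | intermediate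
10 | tetronic acid (4-hydroxyfuran-2(5H)-one) | O=C1C=C(O)CO1 | starting material
11 | 4-chlorofuran-2(5H)-one | O=C1C=C(Cl)CO1 | intermediate
12 | 2-(tert-butyldimethylsilyloxy)-4-chlorofuran | CC(C)(C)[Si](C)(C)Oc1cc(Cl)co1 | intermediate (not isolated)
13 | methyl (5S,6S,7S)-5,8-bis(tert-butyldimethylsilyloxy)-8-(3-chloro-5-oxo-2,5-dihydrofuran-2-yl)-6,7-(isopropylidenedioxy)octanoate (epimers at C8 and at the furanone carbon) | O=C1C=C(Cl)C(O1)C(O[Si](C)(C)C(C)(C)C)[C@H]2OC(C)(C)O[C@@H]2[C@H](CCCC(=O)OC)O[Si](C)(C)C(C)(C)C | intermediate (not isolated)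
14 | methyl (5S,6S,7R,8Z)-5-(tert-butyldimethylsilyloxy)-8-(3-chloro-5-oxofuran-2(5H)-ylidene)-6,7-(isopropylidenedioxy)octanoate | O=C1C=C(Cl)/C(=C/[C@H]2OC(C)(C)O[C@@H]2[C@H](CCCC(=O)OC)O[Si](C)(C)C(C)(C)C)O1 | intermediate
15 | (Z)-oct-2-en-1-ol | CCCCC/C=C\CO | starting material
16 | (Z)-1-chlorooct-2-ene | CCCCC/C=C\CCl | intermediate
17 | (Z)-oct-2-enylbarium chloride | CCCCC/C=C\C[Ba]Cl | intermediate (not isolated)
18 | barium lactol alkoxide, 1,2-adduct of 17 to C12 of 14 (C12 epimers) | CCCCC/C=C\CC1(O[Ba]Cl)C=C(Cl)/C(=C/[C@H]2OC(C)(C)O[C@@H]2[C@H](CCCC(=O)OC)O[Si](C)(C)C(C)(C)C)O1 | intermediate (not isolated)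
19 | barium (Z)-enolate (C8=C9) of the ring-opened (Z)-2-chloro-ene-1,4-dione with the C12 ketone | CCCCC/C=C\CC(=O)/C=C(Cl)\C(O[Ba]Cl)=C\[C@H]1OC(C)(C)O[C@@H]1[C@H](CCCC(=O)OC)O[Si](C)(C)C(C)(C)C | intermediate (not isolated)
20 | methyl (5S,6S,7R,8R,12S,14Z)-5-(tert-butyldimethylsilyloxy)-10-chloro-12-hydroxy-6,7-(isopropylidenedioxy)-9-oxoprosta-10,14-dien-1-oate | CCCCC/C=C\C[C@@]1(O)C=C(Cl)C(=O)[C@@H]1[C@H]2OC(C)(C)O[C@@H]2[C@H](CCCC(=O)OC)O[Si](C)(C)C(C)(C)C | intermediate
21 | methyl (5S,6R,7R,8R,12S,14Z)-10-chloro-5,6,7,12-tetrahydroxy-9-oxoprosta-10,14-dien-1-oate | CCCCC/C=C\C[C@@]1(O)C=C(Cl)C(=O)[C@@H]1[C@@H](O)[C@H](O)[C@H](CCCC(=O)OC)O | intermediate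
22 | Punaglandin 2, methyl (5S,6R,7R,8R,12S,14Z)-5,6,7-triacetoxy-10-chloro-12-hydroxy-9-oxoprosta-10,14-dien-1-oate | CCCCC/C=C\C[C@@]1(O)C=C(Cl)C(=O)[C@@H]1[C@@H](OC(C)=O)[C@H](OC(C)=O)[C@H](CCCC(=O)OC)OC(C)=O | target

**Step count and risks**
Total step count: 13. Longest linear sequence: 11 steps (steps 1–7, 9, 11, 12, 13).

Steps most likely to fail:

1. Step 11 (proposed method). What may go wrong: loss of α-regioselectivity or Z-geometry of the allylmetal, competing attack at the methyl ester or at C10, deprotonation at C7, or poor facial control in the aldol closure. The fallback uses known reaction types, sets out from aldehyde 9 and chloride 16 and comes back at triol 21.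
   - 2,5-Dibromofuran is monolithiated (n-BuLi, THF, −78 °C) and alkylated with 16 to give 2-bromo-5-[(Z)-oct-2-en-1-yl]furan F1.
   - Bromine–lithium exchange (n-BuLi, −78 °C) and addition to 9 give the furylcarbinol F2.
   - Piancatelli rearrangement (Dy(OTf)3 cat., MeCN–H2O, 80 °C) gives the chlorine-free hydroxycyclopentenone F3. This is a known route from 5-alkyl-2-furylcarbinols to 4-alkyl-4-hydroxy-5-substituted cyclopent-2-enones and forms the same C8–C12 bond by conrotatory 4π closure. If needed, the epimerisable C8 centre is equilibrated (Et3N) to the trans arrangement of the two carbon chains.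
   - Nucleophilic epoxidation (t-BuOOH, DBU, 0 °C) gives the 10,11-epoxy ketone F4.
   - HCl in MeOH should open the epoxide at C10, dehydrate to the 2-chloro-enone and at the same time remove acetonide and silyl ether, so the sequence rejoins at 21.
   - The price is weaker control of the ring configuration relative to C7 (diastereomer separation expected) and a longer sequence.

2. Step 9. What may go wrong: attack of the amidine or amine base at the chlorine-bearing C10, epimerisation of the α-alkoxy aldehyde, or formation of an E/Z mixture. The fallback is a Wittig route that sets out from 11 and 9 and comes back at 14: radical bromination of 11 (NBS, AIBN, PhCF3, reflux) gives 5-bromo-4-chlorofuran-2(5H)-one F5; PPh3 (toluene, rt) gives (3-chloro-5-oxo-2,5-dihydrofuran-2-yl)triphenylphosphonium bromide F6; its stabilised ylide (Et3N, CH2Cl2, 0 °C) olefinates 9 to 14, and any (E)-isomer is isomerised with catalytic iodine in daylight.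

3. Step 12. What may go wrong: acid-promoted loss of the C7 oxygen function β to the C9 ketone, ketal formation between the freed hydroxyls and C9, or δ-lactonisation of C5–OH onto the ester. The fallback sets out from 20 and comes back at 21: the C9 ketone is taken out of play by Luche reduction (NaBH4, CeCl3·7H2O, MeOH, −78 °C) to the C9 allylic alcohol F7; acetonide and silyl ether are then removed with HCl in MeOH to give the pentaol F8; MnO2 (CH2Cl2, rt) re-oxidises only the allylic C9 alcohol and returns 21.

**Further compounds**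
F1 | step 11 | 2-bromo-5-[(Z)-oct-2-en-1-yl]furan | CCCCC/C=C\Cc1ccc(Br)o1
F2 | step 11 | methyl (5S,6S,7R)-5-(tert-butyldimethylsilyloxy)-8-hydroxy-6,7-(isopropylidenedioxy)-8-{5-[(Z)-oct-2-enyl]furan-2-yl}octanoate (C8 epimers) | CCCCC/C=C\Cc1ccc(o1)C(O)[C@H]2OC(C)(C)O[C@@H]2[C@H](CCCC(=O)OC)O[Si](C)(C)C(C)(C)C
F3 | step 11 | methyl (5S,6S,7R,8R,12R,14Z)-5-(tert-butyldimethylsilyloxy)-12-hydroxy-6,7-(isopropylidenedioxy)-9-oxoprosta-10,14-dien-1-oate (chlorine-free analogue of 20) | CCCCC/C=C\C[C@@]1(O)C=CC(=O)[C@@H]1[C@H]2OC(C)(C)O[C@@H]2[C@H](CCCC(=O)OC)O[Si](C)(C)C(C)(C)C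
F4 | step 11 | 10,11-epoxide of F3 (epoxide configuration immaterial) | CCCCC/C=C\C[C@@]1(O)C2OC2C(=O)[C@@H]1[C@H]3OC(C)(C)O[C@@H]3[C@H](CCCC(=O)OC)O[Si](C)(C)C(C)(C)C
F5 | step 9 | 5-bromo-4-chlorofuran-2(5H)-one (racemic) | O=C1C=C(Cl)C(Br)O1
F6 | step 9 | (3-chloro-5-oxo-2,5-dihydrofuran-2-yl)triphenylphosphonium bromide | O=C1C=C(Cl)C(O1)[P+](c2ccccc2)(c3ccccc3)c4ccccc4.[Br-]
F7 | step 12 | 20 with the C9 ketone reduced to the allylic alcohol (C9 epimers) | CCCCC/C=C\C[C@@]1(O)C=C(Cl)C(O)[C@@H]1[C@H]2OC(C)(C)O[C@@H]2[C@H](CCCC(=O)OC)O[Si](C)(C)C(C)(C)C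
F8 | step 12 | methyl 10-chloro-5,6,7,9,12-pentahydroxyprosta-10,14-dien-1-oate (C9 epimers, other centres as in 21) | CCCCC/C=C\C[C@@]1(O)C=C(Cl)C(O)[C@@H]1[C@@H](O)[C@H](O)[C@H](CCCC(=O)OC)O
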